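The earlier runs and the new flask were computed with made-up constants, and the scatter is random.

- 0.511 lifetimes of the electrophile were spent in the birch run by 8.00 min. Lifetimes spent, N, are the natural logarithm of electrophile charged over electrophile left, the clock of a pseudo-first-order loss. Product and electrophile add to 99.0% in that reading, so product is taken as the charge minus the fraction e^(−N) left.

| setting | oak | birch | west | east |
|---|---|---|---|---|
| electrophile | 20 mM | 20 mM | 20 mM | 20 mM |
| free base | 1.5 equiv | 1.5 equiv | 1.50 equiv | 1.50 equiv |
| protonated nucleophile | 0.69 equiv | 4.6 equiv | 1.30 equiv | 5.20 equiv |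
| protic impurity | 10 mM | 10 mM | 10.0 mM | 10.0 mM |
| temperature | 5 °C | 16 °C | 20 °C | 0 °C |
| remark | run made earlier | run made earlier |  |  |
| time |  |  | 8.0 min | 8.0 min |

| run | time / min | product / % | electrophile / % |
|---|---|---|---|
| oak | 2.00 | 2 | 96 |
| oak | 5.00 | 9 | 91 |
| oak | 6.00 | 9 | 90 |
| oak | 10.0 | 16 | 83 |
| oak | 12.0 | 14 | 83 |
| oak | 15.0 | 18 | 82 |
| birch | 1.00 | 11 | 88 |
| birch | 2.50 | 23 | 80 |
| birch | 3.00 | 25 | 76 |
| birch | 5.00 | 32 | 69 |
| birch | 6.00 | 36 | 64 |
| birch | 8.00 | 39 | 60 |

(each reading ± 1.5 percentage points)

- the earlier runs were read with a standard deviation of 1.5 percentage points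

1. which of the two ends with the higher amount of product, in percent of the electrophile charged ("neither" if they lie within 2 percentage points) (west / east / neither)
2. product at the end, in percent of the electrophile charged, west
3. product at the end, in percent of the electrophile charged, east

- Oak spent 0.0186 min⁻¹ over 10.0 min and birch 0.0639 min⁻¹, so the read ratio G is 3.43. G mixes a step in protonated nucleophile with a step in temperature.
- First extreme: G is wholly temperature. West then spends 0.799 lifetimes, giving 55.0% product, and east 0.0852, giving 8.17%.
- Second extreme: G is wholly charge, with order n = 0.649 in protonated nucleophile. West then spends 0.225, giving 20.1%, and east 0.553, giving 42.5%. The ranking has reversed.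
- These two runs cannot split G, so this reckoning commits to an equal split of ln G, the geometric mean of the extremes. West spends 0.424, giving 34.6%, and east 0.217, giving 19.5%, so west ends higher.
- The forecast differs in its numbers but not its ranking: west, with 30% for west and 23% for east, while warning that the “order and temperature effects are confounded”.

    electrophile + nucleophile → acid set free + product (k = 9.70 M⁻¹ min⁻¹, Ea = 46.0 kJ mol⁻¹)
    nucleophile + acid set free ⇌ protonated nucleophile, settled at all times (K = 11000 M⁻¹, ΔH = −29.0 kJ mol⁻¹)
    acid set free + free base ⇌ salt of the base, settled at all times (K = 3600 M⁻¹, ΔH = −29.0 kJ mol⁻¹)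
    protic impurity + free base → quenched reagent (k = 42.0 M⁻¹ min⁻¹, Ea = 37.0 kJ mol⁻¹)
    crystals ⇌ acid set free, rate k5*(cs5 - [acid set free]) while solid is left; crystals form when [acid set free] > cs5 (solubility = 11.0 mM, k = 0.890 min⁻¹)
    (constants at 20 °C)

- West ends at 30.8% and east at 22.5%, so west leads. With 69% and 77% of the electrophile left, west spent 0.371 lifetimes and east 0.255, each between its extremes. The neighbouring flask repeats east at −25 °C. The equal split from 0.511, with the temperature step scaled from east's own first extreme, gives it 0.0535 lifetimes, or 5.21% product. That flask ends at 4.25% product, with 96% of its electrophile left.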